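The runs are simulated from invented constants, noise included.

Follow partner B. These are the flasks, the readings and the questions:

common to all: substrate 0.10 M

| charge | partner A | partner B | remark | time |
|---|---|---|---|---|
| violet | 0.066 M | 0.20 M | run made earlier |  |
| grey | 0.16 M | 0.20 M | run made earlier |  |
| Monday's | 0.0600 M | 0.200 M |  | 15 d |
| Saturday's | 0.120 M | 0.200 M |  | 15 d |
| Tuesday's | 0.200 M | 0.200 M |  | 15 d |

| run | time / d | target / % | substrate / % |
|---|---|---|---|
| violet | 1.67 | 12.0 | 27.3 |
| violet | 3.00 | 14.8 | 14.7 |
| violet | 5.00 | 15.4 | 8.5 |
| violet | 6.00 | 16.1 | 6.5 |
| violet | 8.00 | 16.5 | 3.8 |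
| grey | 1.67 | 14.2 | 43.3 |
| grey | 3.00 | 18.7 | 36.4 |
| grey | 5.00 | 19.8 | 33.7 |
| grey | 6.00 | 22.3 | 33.8 |
| grey | 8.00 | 20.8 | 34.4 |

(readings scatter by 1 percentage point)

1. amount of target at the end, in percent of the substrate charged for Monday's, Saturday's, Tuesday's, in this order
2. how the row runs (falls, then rises / rises all the way / rises, then falls / hardly changes / falls all the way)

- a reading or a percentage of target counts all its forms, free or not
- "hardly changes" means that all values lie within two and a half points (for a concentration: within two and a half percent of the largest)

Violet and grey differ in their charge of partner A, yet they end differently. Violet's substrate keeps falling, to 3.8 % at 8.00 d, while grey's stands near 34.4 % from 5.00 d onwards. I assume that substrate and partner A each take one partner B. Violet's partner B then covers 1.20 of the combined demand, but grey's covers 0.769. So grey stops because partner B is its limiting reagent, and by this count the partner A left in grey is 16.0 % of its charge.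

If both steps are first order in each partner, the two consumers share the same partner B, so one ratio stays frozen through a flask. This selectivity factor, the logarithm of the substrate fraction left over the logarithm of the partner A fraction left, reads 0.582 from grey.

Tuesday's charges partner A and partner B equally, and its partner B covers 0.667 of the combined demand. So if partner B comes down to zero, as I reckon, the partner A left in Tuesday's equals the partner B taken by substrate, and the substrate left is that partner A fraction raised to the power of the factor. Trying 0.5 for the substrate left gives 44.6 %, and trying that gives 47.3 %, so I reckon on about 46.0 % left. Grey's target per substrate used is 0.317, which is more than violet's 0.172. Grey's ratio puts Tuesday's near 17.1 %. Monday's is covered at 1.25, like violet, so I expect about violet's 16.5 %.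

The forecast gives 15.5 %, 22 % and 19 %, with the shape rises, then falls, “so the row peaks”. Its Tuesday figure stands above mine.

The flask gives 14.6 %, 21.9 % and 18.0 %: rises, then falls.

    substrate + partner B → open intermediate (k = 0.300 M⁻¹ h⁻¹)
    partner B + partner A → second intermediate (k = 0.480 M⁻¹ h⁻¹)
    open intermediate + second intermediate ⇌ target (K = 3.80 M⁻¹, k = 1.30 M⁻¹ h⁻¹)
    crystals ⇌ target, rate k4*(cs4 - [target]) while solid is left; crystals form when [target] > cs4 (solubility = 49.0 mM, k = 0.190 h⁻¹)

On Tuesday's, partner B stands at 0 % of its charge at 15.0 d. Raising Tuesday's partner A left, 28 %, to the power of the factor gives 47.7 % substrate left, and Tuesday's flask holds 44.8 % of substrate at the end. On Saturday's, partner A left at 5.0 % gives 17.5 % by the same power, and Saturday's flask holds 15.4 % of substrate at the end.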